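(The data come from a simulation with constants of no real substance; noise was put on by code.)

I count shares. The flask, its earlier runs and the questions stand here:

| flask | starting material | partner | rival reagent | protic impurity | temperature | remark | time |
|---|---|---|---|---|---|---|---|
| beta | 0.097 M | 0.50 equiv | 0.60 equiv | 0.0485 M | 110 °C | the very flask that is asked about, followed so far |  |
| delta | 0.097 M | 0.50 equiv | 0.60 equiv | 0.0485 M | 105 °C | run made earlier |  |
| flask | 0.097 M | 0.500 equiv | 0.600 equiv | 0.0485 M | 110 °C |  | 80 min |

| run | time / min | target / % |
|---|---|---|
| beta | 4.00 | 25.1 |
| beta | 12.0 | 34.6 |
| beta | 20.0 | 38.1 |
| beta | 30.0 | 40.2 |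
| beta | 50.0 | 42.5 |
| delta | 4.00 | 20.9 |
| delta | 12.0 | 31.1 |
| delta | 20.0 | 36.3 |
| delta | 30.0 | 38.5 |
| delta | 50.0 | 40.5 |

(each reading ± 0.5 percentage points)

- spring: at 80 min add partner, 100% of the amount charged, then wait 25 min
- summer: at 80 min take out 90% of the target then present, then wait 25 min
- noon: at 80 min raise the temperature by 25 K, then wait 25 min
- midnight: change nothing and wait 25 min more

- what is taken out of target is counted as made
- the numbers in the tables scatter by 0.5 percentage points (one standard deviation)
- additions bring no volume worth counting

- target, in percent of the starting material first charged, at 80 min
- which option adds most target ("none" when 2 percentage points or less is all one gets) (spring / summer / noon / midnight / none)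
- target present, with what was taken out counted in, in percent of the starting material first charged, after noon
- target present, with what was taken out counted in, in percent of the starting material first charged, after midnight

Two versions of the beta flask fit in my head. If the rival reagent does nothing, the partner is the limiting reagent and the target stops at 50.0% of the starting material. If rival and partner are equally fast, the symmetric case, the starting material divides by charge and the target stops at 45.5%, the partner's charge over both charges: the partner's share.

The beta readings, highest 42.5%, lie below both stops, so I ask which of the two their tail heads for. From 30.0 min to 50.0 min time grows by a factor of 1.67, the gap to the share shrinks by 1.78, and the gap to the other ceiling shrinks by 1.31. So I take the share as the end, with a gap falling as one over time. That gives 43.6% at 80 min and 44.0% after 25 min more.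

The headroom to the share is 1.8 percentage points, under the margin of 2 points, so I expect neither midnight nor noon to clear it, and summer shows me no reverse step to exploit. Spring is my weak point: my share leaves 4.06% of the starting material unspent, which fresh partner might take. I still call none, narrowly.

The forecast gives 43.9% (43.2% to 44.7%), 44.9% after noon, 44.4% after midnight, and best none: “Extra partner can capture at most the remaining 2% or so”. Its figure for now stands above mine.

The flask gives 43.4%, 44.4% after noon, 43.8% after midnight and best none, with spring adding 1.3 points.

    starting material + partner → target (k = 2.86 M⁻¹ min⁻¹, Ea = 90.0 kJ mol⁻¹)
    starting material + rival reagent → side product (k = 0.598 M⁻¹ min⁻¹, Ea = 71.0 kJ mol⁻¹)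
    rival reagent + protic impurity → quenched reagent (k = 7.20 M⁻¹ min⁻¹, Ea = 51.0 kJ mol⁻¹)
    2 starting material → self-condensation product (k = 1.09 M⁻¹ min⁻¹, Ea = 92.0 kJ mol⁻¹)
    (constants at 110 °C)

Left until 800 min, the flask reaches 44.5%, beside the share of 45.5%. But the remainder is not mainly the rival's: at 80.0 min the flask holds 8.17% side product against 47.1% self-condensation product. On the neighbour flask with 1.20 equiv of partner, the share is 66.7%. That flask gives 69.0% target, with 5.54% side product and 25.5% self-condensation product.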